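**Plan**
- Retrosynthesis: the C5–O allyl and C3–O methyl bonds are cut first, then both ArCH2–CH=CMe2 bonds (side chains at C2 and C4) in one operation, then the carbonates and the two benzylic alcohols back to aldehydes, and last the C4–CHO and C2–CHO bonds, which leads to pinosylvin.
- Enabling feature: with the central ring numbered C1 (styryl), C2 (prenyl), C3 (OMe), C4 (prenyl), C5 (OH), C6 (H), both prenyl CH2 carbons are ortho to the C3 oxygen, so each can serve as the exocyclic carbon of an ortho-quinone methide of the C3 phenol.
- Forward: no ring is formed. The carbon chain is joined in the order C2 formyl (Vilsmeier–Haack), C4 formyl (magnesium phenoxide), then, after C5-O-allylation, reduction and carbonate formation, both alkenyl groups in a twofold quinone methide alkenylation. O-Methylation at C3 and deallylation at C5 finish the route.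
- Stereochemistry: there is no stereocentre. The E double bond of the stilbene comes with pinosylvin and is carried through unchanged; the prenyl double bonds have no geometry.

Key step: step 6

Remark: the central ring keeps the numbering C1–C6 of the plan in every step, and the alkenyl Grignard reagent is taken as the commercial THF solution.
Assumption: in the key step the benzylic carbonate at C2, para to the C5 ether oxygen, is written as leaving first; the opposite order would lead to the same product.

**Step 1**
Reactants: 1 pinosylvin, 5-[(E)-2-phenylethenyl]benzene-1,3-diol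
Product: 3 2,4-dihydroxy-6-[(E)-2-phenylethenyl]benzaldehyde, via aryl iminium chloride 2 (not isolated)
Conditions: POCl3 (1.2 equiv), DMF, MeCN, 0 °C → rt; then H2O, 50 °C
Reagents that add atoms: N,N-dimethylformamide CN(C)C=O; water O
Why: Vilsmeier–Haack formylation: the chloroiminium ion should attack C2, which is ortho to one hydroxyl and para to the other, as in other 5-substituted resorcinols where the more crowded carbon between the hydroxyls is avoided, and the iminium salt 2 is hydrolysed to the aldehyde on aqueous work-up, while the stilbene double bond is far less nucleophilic than the resorcinol ring.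

**Step 2**
Reactants: 3 2,4-dihydroxy-6-[(E)-2-phenylethenyl]benzaldehyde
Product: 5 2,4-dihydroxy-6-[(E)-2-phenylethenyl]benzene-1,3-dicarbaldehyde, via hydroxymethyl intermediate 4 (not isolated)
Conditions: MgCl2 (anhydrous), Et3N, (CH2O)n, MeCN, reflux; then 1 M HCl
Reagents that add atoms: formaldehyde (as paraformaldehyde) C=O
Why: Magnesium-mediated ortho-formylation of a phenol (Casnati–Skattebøl reaction): formaldehyde held on the magnesium phenoxide should be delivered to C4, which is ortho to both oxygens and carries the enolate character of the C5 oxygen because the C3 oxygen is tied up in a chelate with the C2 formyl group, whereas C6 is shielded by the styryl group, and the hydroxymethyl compound 4 formed first is oxidised to the aldehyde by hydride transfer to a second formaldehyde.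

**Step 3**
Reactants: 5 2,4-dihydroxy-6-[(E)-2-phenylethenyl]benzene-1,3-dicarbaldehyde
Product: 6 2-hydroxy-6-[(E)-2-phenylethenyl]-4-(prop-2-enyloxy)benzene-1,3-dicarbaldehyde
Conditions: allyl bromide (1.05 equiv), KHCO3, DMF, rt → 40 °C
Reagents that add atoms: allyl bromide C=CCBr
Why: Williamson etherification with a weak base and one equivalent of halide: the C3 hydroxyl lies between two formyl groups, is the more hindered and the more firmly hydrogen-bonded, so the C5 oxygen, para to the C2 formyl group, should be alkylated, in line with the known preference for 4-O-alkylation of 2,4-dihydroxyaryl aldehydes and ketones.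

**Step 4**
Reactants: 6 2-hydroxy-6-[(E)-2-phenylethenyl]-4-(prop-2-enyloxy)benzene-1,3-dicarbaldehyde
Product: 7 2,6-bis(hydroxymethyl)-5-[(E)-2-phenylethenyl]-3-(prop-2-enyloxy)phenol
Conditions: NaBH4, MeOH–THF, 0 °C; then sat. aq NH4Cl
Reagents that add atoms: none
Why: Borohydride reduction of both aryl aldehydes to primary benzylic alcohols, to which the allyl ether, the stilbene and the phenol are inert, with low temperature and a neutral quench to keep the electron-rich salicyl alcohol from ionising.

**Step 5**
Reactants: 7 2,6-bis(hydroxymethyl)-5-[(E)-2-phenylethenyl]-3-(prop-2-enyloxy)phenol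
Product: 8 tert-butyl 2,6-bis({[(tert-butoxy)carbonyl]oxy}methyl)-5-[(E)-2-phenylethenyl]-3-(prop-2-enyloxy)phenyl carbonate (tris-Boc derivative of 7)
Conditions: Boc2O (3.6 equiv), DMAP (cat.), i-Pr2NEt, CH2Cl2, 0 °C → rt
Reagents that add atoms: di-tert-butyl dicarbonate CC(C)(C)OC(=O)OC(=O)OC(C)(C)C
Why: DMAP-catalysed carbonate formation with Boc2O: the phenol is acylated first and the two primary benzylic alcohols follow, so that no phenoxide is left beside a benzylic carbonate and the quinone methide is not set free before step 6.

**Step 6**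
Reactants: 8 tris-Boc derivative of 7; 9 2-methylprop-1-enylmagnesium bromide
Product: 14 2,6-bis(3-methylbut-2-enyl)-5-[(E)-2-phenylethenyl]-3-(prop-2-enyloxy)phenol, via bromomagnesium phenoxide bis(carbonate) 10 (not isolated), via first ortho-quinone methide 11 (not isolated), via monoprenylated bromomagnesium phenoxide 12 (not isolated), via second ortho-quinone methide 13 (not isolated)
Conditions: 9 (6 equiv, 0.5 M in THF), THF, −78 → 0 °C; then sat. aq NH4Cl
Reagents that add atoms: none
Why: One equivalent of 9 attacks the aryl carbonate, the most electrophilic of the three because a phenoxide leaves, and frees magnesium phenoxide 10, which expels tert-butyl carbonate from the C2 benzylic carbon to give ortho-quinone methide 11. Rearomatisation drives 1,4-addition of the alkenyl group to the exocyclic methylene, which forms the first CH2–CH= bond and returns a phenoxide (12) that runs through the same elimination (13) and addition at C4. The closest known reaction type is the Grignard-triggered release of ortho-quinone methides from O-Boc salicyl alcohol derivatives with in situ conjugate addition of the organomagnesium reagent, here passed through twice on one phenol. No ring is closed and no stereocentre is made, and because each prenyl group is assembled at its CH2–CH= bond only the linear, untransposed isomer can form, also at the hindered C2 position. The step needs 1,4- over 1,2-addition and addition faster than quinone methide dimerisation, which the gain in aromaticity, the excess of reagent and the low temperature should secure, and it needs both benzylic carbons to answer to one oxygen, which the ortho relation of C2 and C4 to C3 provides. The allyl ether at C5 cannot give a phenoxide, so the C3 oxygen ends as the only free hydroxyl, ready for methylation.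

**Step 7**
Reactants: 14 2,6-bis(3-methylbut-2-enyl)-5-[(E)-2-phenylethenyl]-3-(prop-2-enyloxy)phenol
Product: 15 2-methoxy-1,3-bis(3-methylbut-2-enyl)-4-[(E)-2-phenylethenyl]-6-(prop-2-enyloxy)benzene
Conditions: MeI, K2CO3, DMF, rt
Reagents that add atoms: iodomethane CI
Why: Williamson O-methylation of the only free hydroxyl: the 2,6-dialkylphenoxide is hindered but still readily O-alkylated by the small electrophile MeI in a dipolar aprotic solvent, and the allyl ether, prenyl groups and stilbene do not react.

**Step 8**
Reactants: 15 2-methoxy-1,3-bis(3-methylbut-2-enyl)-4-[(E)-2-phenylethenyl]-6-(prop-2-enyloxy)benzene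
Product: 16 Chiricanine C, 3-methoxy-2,4-bis(3-methylbut-2-enyl)-5-[(E)-2-phenylethenyl]phenol
Conditions: Pd(PPh3)4 (5 mol %), morpholine, THF, rt
Reagents that add atoms: none
Why: Tsuji–Trost-type deallylation: zerovalent palladium ionises the aryl allyl ether to a π-allyl complex that morpholine captures, while the prenyl groups and the stilbene carry no allylic leaving group, and the neutral conditions avoid the acid-induced cyclisation of the ortho-prenylphenol to a chroman.

**Compound list**
1 | pinosylvin, 5-[(E)-2-phenylethenyl]benzene-1,3-diol | Oc1cc(O)cc(/C=C/c2ccccc2)c1 | starting material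
2 | {2,4-dihydroxy-6-[(E)-2-phenylethenyl]phenyl}methylidene(dimethyl)ammonium chloride | Oc1cc(O)cc(/C=C/c2ccccc2)c1C=[N+](C)C.[Cl-] | intermediate
3 | 2,4-dihydroxy-6-[(E)-2-phenylethenyl]benzaldehyde | Oc1cc(O)cc(/C=C/c2ccccc2)c1C=O | intermediate
4 | 2,4-dihydroxy-3-(hydroxymethyl)-6-[(E)-2-phenylethenyl]benzaldehyde | Oc1c(CO)c(O)cc(/C=C/c2ccccc2)c1C=O | intermediate
5 | 2,4-dihydroxy-6-[(E)-2-phenylethenyl]benzene-1,3-dicarbaldehyde | Oc1c(C=O)c(O)cc(/C=C/c2ccccc2)c1C=O | intermediate
6 | 2-hydroxy-6-[(E)-2-phenylethenyl]-4-(prop-2-enyloxy)benzene-1,3-dicarbaldehyde | Oc1c(C=O)c(OCC=C)cc(/C=C/c2ccccc2)c1C=O | intermediate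
7 | 2,6-bis(hydroxymethyl)-5-[(E)-2-phenylethenyl]-3-(prop-2-enyloxy)phenol | Oc1c(CO)c(OCC=C)cc(/C=C/c2ccccc2)c1CO | intermediate
8 | tert-butyl 2,6-bis({[(tert-butoxy)carbonyl]oxy}methyl)-5-[(E)-2-phenylethenyl]-3-(prop-2-enyloxy)phenyl carbonate | CC(C)(C)OC(=O)Oc1c(COC(=O)OC(C)(C)C)c(OCC=C)cc(/C=C/c2ccccc2)c1COC(=O)OC(C)(C)C | intermediate
9 | 2-methylprop-1-enylmagnesium bromide | CC(C)=C[Mg]Br | starting material
10 | bromomagnesium 2,6-bis({[(tert-butoxy)carbonyl]oxy}methyl)-5-[(E)-2-phenylethenyl]-3-(prop-2-enyloxy)phenoxide | Br[Mg]Oc1c(COC(=O)OC(C)(C)C)c(OCC=C)cc(/C=C/c2ccccc2)c1COC(=O)OC(C)(C)C | intermediate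
11 | 2-({[(tert-butoxy)carbonyl]oxy}methyl)-6-methylidene-5-[(E)-2-phenylethenyl]-3-(prop-2-enyloxy)cyclohexa-2,4-dien-1-one | O=C1C(COC(=O)OC(C)(C)C)=C(OCC=C)C=C(/C=C/c2ccccc2)C1=C | intermediate
12 | bromomagnesium 2-({[(tert-butoxy)carbonyl]oxy}methyl)-6-(3-methylbut-2-enyl)-5-[(E)-2-phenylethenyl]-3-(prop-2-enyloxy)phenoxide | Br[Mg]Oc1c(COC(=O)OC(C)(C)C)c(OCC=C)cc(/C=C/c2ccccc2)c1CC=C(C)C | intermediate
13 | 6-methylidene-2-(3-methylbut-2-enyl)-3-[(E)-2-phenylethenyl]-5-(prop-2-enyloxy)cyclohexa-2,4-dien-1-one | O=C1C(=C)C(OCC=C)=CC(/C=C/c2ccccc2)=C1CC=C(C)C | intermediate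
14 | 2,6-bis(3-methylbut-2-enyl)-5-[(E)-2-phenylethenyl]-3-(prop-2-enyloxy)phenol | Oc1c(CC=C(C)C)c(OCC=C)cc(/C=C/c2ccccc2)c1CC=C(C)C | intermediate
15 | 2-methoxy-1,3-bis(3-methylbut-2-enyl)-4-[(E)-2-phenylethenyl]-6-(prop-2-enyloxy)benzene | COc1c(CC=C(C)C)c(OCC=C)cc(/C=C/c2ccccc2)c1CC=C(C)C | intermediate
16 | Chiricanine C, 3-methoxy-2,4-bis(3-methylbut-2-enyl)-5-[(E)-2-phenylethenyl]phenol | COc1c(CC=C(C)C)c(O)cc(/C=C/c2ccccc2)c1CC=C(C)C | target

Total step count: 8. Longest linear sequence: 8 steps, from pinosylvin 1 to 16.

**Steps most likely to fail**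

Step 2. The ring of 3 is deactivated by its formyl group, so the formylation may stall, and formaldehyde-bridged oligomerisation or attack at C6 could then take over. The fallback sets out from 3 and separates halogenation from carbon introduction. Iodination with I2 and HIO3 in aqueous EtOH, which in chelated 2,4-dihydroxyaryl carbonyl compounds takes the carbon between the hydroxyls, should give 2,4-dihydroxy-3-iodo-6-[(E)-2-phenylethenyl]benzaldehyde F1; any C6 iodide could be removed at this stage. Palladium-catalysed reductive carbonylation of the aryl iodide (PdCl2(PPh3)2, CO, Et3SiH, Na2CO3, DMF, 80 °C) would then deliver the dialdehyde, and the route is rejoined at 5.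

Step 3. The allyl group may go onto the wrong oxygen or onto both, because both hydroxyls of 5 are hydrogen-bonded to a formyl group and differ mainly in crowding. The fallback sets out from 5 and postpones the differentiation of the two oxygens until after the alkenylation, where it rests on sterics alone:
- NaBH4 reduction should give 2,4-bis(hydroxymethyl)-5-[(E)-2-phenylethenyl]benzene-1,3-diol F2.
- Exhaustive carbonate formation (Boc2O, DMAP, i-Pr2NEt) should give its tetrakis(tert-butyl carbonate) F3.
- Excess 9 would unmask both phenoxides and form the same two CH2–CH= bonds, giving 2,4-bis(3-methylbut-2-enyl)-5-[(E)-2-phenylethenyl]benzene-1,3-diol F4.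
- The C5 hydroxyl, which has one ortho substituent, should then be silylated in preference to the C3 hydroxyl, which has two (TIPSCl, imidazole, DMF), to give 2,6-bis(3-methylbut-2-enyl)-5-[(E)-2-phenylethenyl]-3-[tri(propan-2-yl)silyloxy]phenol F5.
- Methylation (MeI, K2CO3, DMF) should give [3-methoxy-2,4-bis(3-methylbut-2-enyl)-5-[(E)-2-phenylethenyl]phenoxy]tri(propan-2-yl)silane F6, and desilylation with TBAF in THF returns to the route at the target 16.

Step 6. The second elimination–addition cycle may lag behind the first, so that a quinone methide dimerises or is trapped by a phenoxide, or the reagent may be consumed at the benzylic carbonates without productive unmasking of the phenol. The fallback sets out from 7 and forms the same two bonds by direct substitution without a quinone methide. Methylation of the phenol (MeI, K2CO3, acetone) should give [3-(hydroxymethyl)-2-methoxy-6-[(E)-2-phenylethenyl]-4-(prop-2-enyloxy)phenyl]methanol F7. Conversion of both benzylic alcohols into chlorides (MsCl, i-Pr2NEt, LiCl, CH2Cl2–DMF, 0 °C) would give 1,3-bis(chloromethyl)-2-methoxy-4-[(E)-2-phenylethenyl]-6-(prop-2-enyloxy)benzene F8. CuI-catalysed cross-coupling of the benzylic chlorides with 9 (THF, −30 °C), a known coupling of benzylic halides with alkenyl Grignard reagents, rejoins the route at 15.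

**Further compounds**
F1 | step 2 | 2,4-dihydroxy-3-iodo-6-[(E)-2-phenylethenyl]benzaldehyde | Oc1c(I)c(O)cc(/C=C/c2ccccc2)c1C=O
F2 | step 3 | 2,4-bis(hydroxymethyl)-5-[(E)-2-phenylethenyl]benzene-1,3-diol | Oc1c(CO)c(O)cc(/C=C/c2ccccc2)c1CO
F3 | step 3 | tetrakis(tert-butyl carbonate) of 2,4-bis(hydroxymethyl)-5-[(E)-2-phenylethenyl]benzene-1,3-diol | CC(C)(C)OC(=O)Oc1c(COC(=O)OC(C)(C)C)c(OC(=O)OC(C)(C)C)cc(/C=C/c2ccccc2)c1COC(=O)OC(C)(C)C
F4 | step 3 | 2,4-bis(3-methylbut-2-enyl)-5-[(E)-2-phenylethenyl]benzene-1,3-diol | Oc1c(CC=C(C)C)c(O)cc(/C=C/c2ccccc2)c1CC=C(C)C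
F5 | step 3 | 2,6-bis(3-methylbut-2-enyl)-5-[(E)-2-phenylethenyl]-3-[tri(propan-2-yl)silyloxy]phenol | Oc1c(CC=C(C)C)c(O[Si](C(C)C)(C(C)C)C(C)C)cc(/C=C/c2ccccc2)c1CC=C(C)C
F6 | step 3 | [3-methoxy-2,4-bis(3-methylbut-2-enyl)-5-[(E)-2-phenylethenyl]phenoxy]tri(propan-2-yl)silane | COc1c(CC=C(C)C)c(O[Si](C(C)C)(C(C)C)C(C)C)cc(/C=C/c2ccccc2)c1CC=C(C)C
F7 | step 6 | [3-(hydroxymethyl)-2-methoxy-6-[(E)-2-phenylethenyl]-4-(prop-2-enyloxy)phenyl]methanol | COc1c(CO)c(OCC=C)cc(/C=C/c2ccccc2)c1CO
F8 | step 6 | 1,3-bis(chloromethyl)-2-methoxy-4-[(E)-2-phenylethenyl]-6-(prop-2-enyloxy)benzene | COc1c(CCl)c(OCC=C)cc(/C=C/c2ccccc2)c1CCl
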